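**Retrosynthetic overview**
- The C8 prenyl group is not attached directly. It is relayed from oxygen: target ⇒ (ammonolysis of three acetates, para-Claisen–Cope shift O5 → C6 → C8) 3,7,4'-tri-O-acetyl-5-O-prenylkaempferol.
- Key disconnection: the O5–CH2 ether bond of that compound ⇒ 3,7,4'-tri-O-acetylkaempferol + tert-butyl prenyl carbonate (palladium-catalysed decarboxylative O-prenylation, the new step). The site of this C–O bond fixes the C8 regiochemistry.
- Triacetate ⇒ kaempferol (selective acetylation, chelated 5-OH left free); carbonate ⇒ prenol + Boc2O.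
- Ring order: rings A, C and B are all bought intact in kaempferol; no ring is formed.

Assumption: the target SMILES has no stereocentre and no stereogenic double bond, so the compound is achiral and no stereocontrol is needed; kaempferol is taken as a bulk commercial flavonol.

**Route**

Step 1
Reactants: 1 kaempferol
Product: 2 3,7,4'-tri-O-acetylkaempferol
Conditions: Ac2O (3.3 equiv), pyridine, 0 °C to rt, 6 h; cold dilute HCl work-up, recrystallise
Reagents that add atoms: acetic anhydride, CC(=O)OC(C)=O
Why: Kinetically selective O-acetylation (esterification): the 5-OH is locked in a strong hydrogen bond to the C4 carbonyl and is acylated far more slowly than the 3-, 7- and 4'-hydroxyls, so three equivalents of anhydride stop at the triacetate.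

Step 2
Reactants: 3 prenol (3-methylbut-2-en-1-ol)
Product: 4 tert-butyl (3-methylbut-2-en-1-yl) carbonate
Conditions: Boc2O (1.2 equiv), n-Bu4NHSO4 (5 mol%), 30% aq NaOH, CH2Cl2, 0 °C to rt
Reagents that add atoms: di-tert-butyl dicarbonate, CC(C)(C)OC(=O)OC(=O)OC(C)(C)C
Why: Phase-transfer O-acylation of a primary allylic alcohol with Boc2O, the standard preparation of allyl tert-butyl carbonates.

Step 3
Reactants: 2 3,7,4'-tri-O-acetylkaempferol; 4 tert-butyl (3-methylbut-2-en-1-yl) carbonate
Product: 5 3,7,4'-tri-O-acetyl-5-O-prenylkaempferol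
Conditions: Pd2(dba)3 (2.5 mol%), dppe (Ph2PCH2CH2PPh2, 6 mol%), THF, 40 °C, 4 (1.3 equiv) added over 1 h
Reagents that add atoms: none
Why: Proposed new method: decarboxylative Tsuji–Trost O-prenylation of the chelated peri-hydroxyl of a polyacylated flavonol, in which zerovalent palladium ionises 4 to a (π-prenyl)palladium cation, CO2 and tert-butoxide, the alkoxide removes the only acidic proton of 2 (5-OH), and the resulting phenoxide attacks the unhindered CH2 terminus from outside the metal; the phenoxide never exceeds the catalyst loading, so the acetyl scrambling seen with K2CO3/prenyl bromide is suppressed; the chelating small-bite-angle diphosphine blocks an acac-like O,O-chelate resting state and favours the less substituted allyl terminus; any tertiary ether re-ionises and drains to the more stable primary ether; the closest known reaction type is the palladium-catalysed decarboxylative allylic etherification of simple non-chelated phenols with allyl tert-butyl carbonates.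

Step 4
Reactants: 5 3,7,4'-tri-O-acetyl-5-O-prenylkaempferol
Product: 9 8-prenylkaempferol, via ortho-dienone 6 (not isolated), via para-dienone 7 (not isolated), via C-prenyl triacetate 8 (not isolated)
Conditions: Eu(fod)3 (10 mol%; fod = 6,6,7,7,8,8,8-heptafluoro-2,2-dimethyl-3,5-octanedionate), NaHCO3, PhCl, 85 °C; evaporate; then 7 M NH3 in MeOH, 0 °C to rt, Ar; evaporate, chromatography
Reagents that add atoms: none
Why: Lewis-acid-catalysed para-Claisen–Cope rearrangement followed by ester ammonolysis: trivalent europium chelates the C4 carbonyl and O5 and accelerates the [3,3] shift of the prenyl ether to the C6 dienone 6, whose crowded 1,1-dimethylallyl group undergoes a Cope shift to C8 (dienone 7) faster than 6 enolises in the aprotic buffered medium, enolisation of 7 gives 8, and NH3/MeOH removes the three acetates without acid so the prenyl group cannot cyclise onto the 7-OH; the sp3 centres of 6 and 7 are transient and racemic and none survives in 9.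

**Compound list**

1 | kaempferol | O=c1c(O)c(-c2ccc(O)cc2)oc2cc(O)cc(O)c12 | starting material
2 | 3,7,4'-tri-O-acetylkaempferol (5-OH free) | CC(=O)Oc1ccc(cc1)-c1oc2cc(OC(C)=O)cc(O)c2c(=O)c1OC(C)=O | intermediate
3 | prenol (3-methylbut-2-en-1-ol) | CC(C)=CCO | starting material
4 | tert-butyl (3-methylbut-2-en-1-yl) carbonate | CC(C)=CCOC(=O)OC(C)(C)C | intermediate
5 | 3,7,4'-tri-O-acetyl-5-O-prenylkaempferol | CC(C)=CCOc1cc(OC(C)=O)cc2oc(-c3ccc(OC(C)=O)cc3)c(OC(C)=O)c(=O)c12 | intermediate
6 | ortho-dienone: 3,7-diacetoxy-2-(4-acetoxyphenyl)-6-(2-methylbut-3-en-2-yl)-6H-chromene-4,5-dione (not isolated, racemic) | C=CC(C)(C)C1C(=O)C2=C(C=C1OC(C)=O)OC(c1ccc(OC(C)=O)cc1)=C(OC(C)=O)C2=O | intermediate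
7 | para-dienone: 3,7-diacetoxy-2-(4-acetoxyphenyl)-8-(3-methylbut-2-en-1-yl)-8H-chromene-4,5-dione (not isolated, racemic) | CC(C)=CCC1C(OC(C)=O)=CC(=O)C2=C1OC(c1ccc(OC(C)=O)cc1)=C(OC(C)=O)C2=O | intermediate
8 | 3,7,4'-tri-O-acetyl-8-prenylkaempferol (not isolated) | CC(C)=CCc1c(OC(C)=O)cc(O)c2c(=O)c(OC(C)=O)c(-c3ccc(OC(C)=O)cc3)oc12 | intermediate
9 | 8-prenylkaempferol (achiral) | CC(C)=CCc1c(O)cc(O)c2c(=O)c(O)c(-c3ccc(O)cc3)oc12 | target

**Step count and risks**

Total steps: 4 (three on the main line plus one reagent preparation). Longest linear sequence: 3 (1 → 2 → 5 → 9).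

Most likely to fail, first: step 3, the new etherification. The chelated phenoxide is a weak nucleophile, and tertiary-ether formation, C-allylation or acetyl transfer may compete. Fallback, known chemistry: a Mitsunobu etherification. It sets out from 2, which is treated with prenol 3, PPh3 and DIAD in THF at 0 °C to rt; this alkylates the chelated 5-OH of acetylated flavonoids under neutral conditions. It comes back to the route at 5, and step 2 is then not needed. New compounds on this path: none F0.

Second: step 4. The ortho-dienone 6 may enolise before the Cope shift and give the 6-(1,1-dimethylallyl) isomer, or the acetates may interfere with the europium catalyst. Fallback: replace the para relay from O5 by an ortho-Claisen shift from O7. It sets out from 1 and runs as follows: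
- Exhaustive acetylation (Ac2O, pyridine, DMAP, 60 °C) gives kaempferol tetraacetate F4.
- PhSH and imidazole in NMP at 0 °C remove the most labile 7-O-acetyl to give 3,5,4'-tri-O-acetylkaempferol F5.
- Pd(PPh3)4 with carbonate 4 in THF at 0 °C (kinetic attack of an unhindered phenoxide at the tertiary allyl terminus) gives 7-O-(2-methylbut-3-en-2-yl)-3,5,4'-tri-O-acetylkaempferol F6.
- Heating in toluene at 110 °C effects the aromatic Claisen shift. With O5 acetylated there is no chelate to steer it to C6, so it should go mainly to C8 (the preference shown by 7-allyloxychromones) and give 3,5,4'-tri-O-acetyl-8-prenylkaempferol F7 directly.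
- NH3 in MeOH then comes back to the route at 9.

Third: step 1. Mixtures of di-, tri- and tetra-acetates may form. Fallback: change to base-stable acetal protection. It sets out from 1 and runs as follows:
- MOMCl (3.3 equiv) and i-Pr2NEt in CH2Cl2 at 0 °C give 3,7,4'-tris-O-(methoxymethyl)kaempferol F1, the chelated 5-OH again staying free.
- Prenyl bromide and K2CO3 in refluxing acetone give 5-O-prenyl-3,7,4'-tris-O-(methoxymethyl)kaempferol F2.
- Eu(fod)3 and NaHCO3 in PhCl at 85 °C give 8-prenyl-3,7,4'-tris-O-(methoxymethyl)kaempferol F3.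
- Dilute HCl in MeOH at 40 °C, kept short to avoid cyclisation of the prenyl group onto the 7-OH, comes back to the route at 9.

**Further compounds**

F1 | step 1 | 3,7,4'-tris-O-(methoxymethyl)kaempferol | COCOc1ccc(cc1)-c1oc2cc(OCOC)cc(O)c2c(=O)c1OCOC
F2 | step 1 | 5-O-prenyl-3,7,4'-tris-O-(methoxymethyl)kaempferol | CC(C)=CCOc1cc(OCOC)cc2oc(-c3ccc(OCOC)cc3)c(OCOC)c(=O)c12
F3 | step 1 | 8-prenyl-3,7,4'-tris-O-(methoxymethyl)kaempferol | CC(C)=CCc1c(OCOC)cc(O)c2c(=O)c(OCOC)c(-c3ccc(OCOC)cc3)oc12
F0 | step 3 | none | none
F4 | step 4 | kaempferol tetraacetate (3,5,7,4'-tetra-O-acetylkaempferol) | CC(=O)Oc1ccc(cc1)-c1oc2cc(OC(C)=O)cc(OC(C)=O)c2c(=O)c1OC(C)=O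
F5 | step 4 | 3,5,4'-tri-O-acetylkaempferol (7-OH free) | CC(=O)Oc1ccc(cc1)-c1oc2cc(O)cc(OC(C)=O)c2c(=O)c1OC(C)=O
F6 | step 4 | 7-O-(2-methylbut-3-en-2-yl)-3,5,4'-tri-O-acetylkaempferol | C=CC(C)(C)Oc1cc(OC(C)=O)c2c(=O)c(OC(C)=O)c(-c3ccc(OC(C)=O)cc3)oc2c1
F7 | step 4 | 3,5,4'-tri-O-acetyl-8-prenylkaempferol (7-OH free) | CC(C)=CCc1c(O)cc(OC(C)=O)c2c(=O)c(OC(C)=O)c(-c3ccc(OC(C)=O)cc3)oc12
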